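**Plan**

- Cuts, in retrosynthetic order: the nonadecanoate C–O bond; the sp2–sp2 bond of the diene next to the quaternary carbon (back to an ethynyl group); the Z C=C of the nine-membered ring (ring-closing metathesis); the exocyclic C=CH2 and the allyl C–C bond (back to a formyl group); in the oxolane, the bond between the O-bearing quaternary carbon and the neighbouring ring-fusion carbon, made together with a 1,2-shift (pinacol-terminated Prins step); the Z-alkene of an allylic diol (Wittig).
- Forward: linalool chain plus glyceraldehyde give a Z-allylic diol, which is ketalised with an alkynyl ketone; the oxolane is formed first (key step), then the nine-membered carbocycle by metathesis, then the diene, then the ester.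
- Enabling feature: the oxolane ring-fusion carbon beta to oxygen carries the sp2 carbon of the exocyclic methylene of the nine-membered ring, a latent acyl group; the oxolane is therefore a 3-acyl-oxolane, and the alkenyl group on the quaternary carbon can come from an alkyne slim enough to sit axial.
- Stereochemistry: the tertiary carbinol comes from (S)-linalool; the quaternary and the chain-bearing ring carbon come from the single carbinol centre of (R)-glyceraldehyde acetonide through one chair (Z-alkene: chain axial; alkynyl axial; CH2OSi equatorial); the third ring carbon is set by equilibration to trans; the ring olefin is Z by ring size; the diene is E by syn-hydrostannation.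

Key step: step 10

Remark (assumption): (S)-(+)-linalool of high enantiomeric purity is taken as commercially available; its stereocentre is never touched.
Remark (numbering used below): oxolane atoms as in 16: O1, C2 (OCH2), C3 (formyl-bearing), C4 (chain-bearing), C5 (quaternary).

**Route**

Step 1
Reactants: 1 (S)-linalool
Product: 2 linalool TBS ether
Conditions: TBSOTf, 2,6-lutidine, CH2Cl2, 0 °C to rt
Reagents that add atoms: tert-butyldimethylsilyl trifluoromethanesulfonate, CC(C)(C)[Si](C)(C)OS(=O)(=O)C(F)(F)F
Why: A silyl triflate with a hindered pyridine base silylates the tertiary allylic alcohol without ionisation (standard silyl ether formation), and the stereocentre is untouched.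

Step 2
Reactants: 2 linalool TBS ether
Product: 4 (4S)-4-[(tert-butyldimethylsilyl)oxy]-4-methylhex-5-en-1-ol, via aldehyde 3 (not isolated)
Conditions: O3 (one equivalent), pyridine, CH2Cl2/MeOH, −78 °C; then NaBH4, −78 to 0 °C
Reagents that add atoms: ozone, [O-][O+]=O
Why: Ozone cleaves the electron-rich trisubstituted alkene much faster than the vinyl group next to the quaternary carbon (chemoselective ozonolysis), and borohydride reduces the aldehyde in the same flask.

Step 3
Reactants: 4 primary alcohol
Product: 5 primary iodide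
Conditions: I2, PPh3, imidazole, CH2Cl2, 0 °C
Reagents that add atoms: iodine, II
Why: Appel iodination of a primary alcohol by SN2 on the alkoxyphosphonium ion, to which the tertiary silyl ether is inert.

Step 4
Reactants: 5 primary iodide
Product: 6 phosphonium iodide
Conditions: PPh3, MeCN, reflux
Reagents that add atoms: triphenylphosphine, c1ccc(cc1)P(c1ccccc1)c1ccccc1
Why: SN2 quaternisation of triphenylphosphine by a primary iodide gives the Wittig salt.

Step 5
Reactants: 6 phosphonium iodide; 7 (R)-glyceraldehyde acetonide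
Product: 9 Z-alkenyl dioxolane, via phosphonium ylide 8 (not isolated)
Conditions: 6, KN(SiMe3)2, THF, −78 °C; then 7, −78 to 0 °C
Reagents that add atoms: none
Why: Salt-free Wittig olefination of a non-stabilised ylide with an alpha-alkoxy aldehyde is Z-selective (early, puckered oxaphosphetane), and the low temperature keeps the alpha stereocentre of 7 intact.

Step 6
Reactants: 9 Z-alkenyl dioxolane
Product: 10 (2S,3Z)-allylic 1,2-diol
Conditions: AcOH/THF/H2O (4:1:1), 40 °C
Reagents that add atoms: none
Why: Mild aqueous acid hydrolyses the terminal acetonide, while the hindered tertiary silyl ether and the Z-allylic alcohol survive.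

Step 7
Reactants: 11 methyl glycolate
Product: 12 methyl (tert-butyldiphenylsilyloxy)acetate
Conditions: TBDPSCl, imidazole, DMF, 0 °C to rt
Reagents that add atoms: tert-butyl(chloro)diphenylsilane, CC(C)(C)[Si](Cl)(c1ccccc1)c1ccccc1
Why: Standard silylation of a primary alcohol.

Step 8
Reactants: 12 silyloxy ester
Product: 13 1-silyloxy-4-(trimethylsilyl)but-3-yn-2-one
Conditions: LiC≡CSiMe3, BF3·OEt2, THF, −78 °C
Reagents that add atoms: lithium (trimethylsilyl)acetylide, [Li]C#C[Si](C)(C)C
Why: BF3-mediated acylation of an alkynyllithium by an ester stops at the ketone because the tetrahedral adduct persists at −78 °C (ynone synthesis from esters).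

Step 9
Reactants: 10 allylic 1,2-diol; 13 ynone
Product: 14 alkynyl ketal (4-alkenyl-1,3-dioxolane, both epimers at C-2)
Conditions: i-PrOSiMe3 (2.2 equiv), Me3SiOTf (5 mol %), CH2Cl2, −40 °C; pyridine quench
Reagents that add atoms: none
Why: Silyl triflate-catalysed ketalisation with an alkoxysilane as water scavenger (Noyori-type conditions) forms the five-membered ketal of the 1,2-diol at low temperature, and both ketal epimers can be used because the next step passes through one planar oxocarbenium ion.

Step 10
Reactants: 14 alkynyl ketal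
Product: 16 cis-formyl oxolane, via oxocarbenium ion 15 (not isolated)
Conditions: SnCl4 (1.5 equiv), CH2Cl2, −78 to −20 °C
Reagents that add atoms: none
Why: SnCl4 ionises the ketal at the allylic oxygen to oxocarbenium ion 15, whose cationic carbon is attacked by the distal carbon of the Z-alkene in a chair transition state (6-endo with respect to the alkene; the new C4–C5 bond closes a transient oxane), and the developing secondary cation is captured by 1,2-shift of the OCH2 carbon, which turns the tin-bound carbinol carbon into the formyl group and contracts the oxane to the oxolane. The closest known reaction type is the pinacol-terminated Prins cyclization of allylic diol acetals to 3-acyltetrahydrofurans, and a 2-oxonia-Cope rearrangement followed by aldol closure runs through the same chair to the same product. At the quaternary C5 the slim linear alkynyl group takes the axial place and the bulky CH2OTBDPS group the equatorial one. At C4 the Z geometry forces the side chain axial, so that it ends trans to the alkynyl group and cis to CH2OSi. The absolute sense comes from the S carbinol carbon, which turns its hydrogen and not its oxygen toward the axial chain (the other chair has a syn-diaxial O/CH2 contact), while C3 arises with formyl cis to the chain and is corrected in step 11. The step needs site selectivity, secured because only the Z-alkene can reach the cationic carbon through a six-membered array, and ring contraction in preference to hydride shift, for which secondary allylic carbinols are known to give formyl products.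

Step 11
Reactants: 16 cis-formyl oxolane
Product: 17 trans-formyl oxolane
Conditions: DBU (0.2 equiv), CH2Cl2, rt
Reagents that add atoms: none
Why: The amidine base equilibrates the formyl-bearing carbon through the enolate to the more stable 3,4-trans isomer (thermodynamic epimerisation alpha to an aldehyde), while C4 and C5 cannot epimerise.

Step 12
Reactants: 17 trans-formyl oxolane
Product: 18 homoallylic alcohols (both carbinol epimers)
Conditions: CH2=CHCH2MgBr, THF, −78 °C
Reagents that add atoms: allylmagnesium bromide, C=CC[Mg]Br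
Why: Grignard addition to the aldehyde at low temperature, the new carbinol centre being of no consequence because it is oxidised in step 13.

Step 13
Reactants: 18 homoallylic alcohols
Product: 19 allyl ketone
Conditions: Dess–Martin periodinane, NaHCO3, CH2Cl2, 0 °C
Reagents that add atoms: none
Why: Buffered Dess–Martin oxidation should give the beta,gamma-unsaturated ketone without conjugation of the olefin or epimerisation.

Step 14
Reactants: 19 allyl ketone
Product: 20 triene (1,1-disubstituted alkene)
Conditions: Zn, CH2Br2, TiCl4, THF/CH2Cl2, 0 °C to rt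
Reagents that add atoms: dibromomethane, BrCBr
Why: The non-basic zinc/titanium methylene reagent (Takai–Lombardo methylenation) converts a hindered, easily enolised ketone into the methylidene compound without enolisation.

Step 15
Reactants: 20 triene
Product: 21 silyl-protected cyclononene-fused oxolane
Conditions: second-generation Grubbs catalyst (10 mol %), CH2Cl2, 1 mM, 40 °C
Reagents that add atoms: none
Why: Ring-closing metathesis, in which the carbene loads on the unhindered allyl terminus and closes onto the linalool-type vinyl group, a nine-membered ring can hold only the Z olefin, and the silylated alkyne flanked by a quaternary carbon is expected to stay out.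

Step 16
Reactants: 21 silyl-protected bicycle
Product: 22 ethynyl diol
Conditions: TBAF, THF, 0 to 45 °C
Reagents that add atoms: none
Why: Fluoride cleaves both silyl ethers and the alkynylsilane in one operation (Si–F bond strength), warming being needed for the tertiary ether.

Step 17
Reactants: 22 ethynyl diol
Product: 24 dienyl diol, via vinylstannane 23 (not isolated)
Conditions: Bu3SnH, Pd2(dba)3 (2.5 mol %), P(2-furyl)3, THF, 0 °C; then 1-bromo-2-methylprop-1-ene, 60 °C
Reagents that add atoms: 1-bromo-2-methylprop-1-ene, CC(C)=CBr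
Why: Palladium-catalysed syn-hydrostannation of the terminal alkyne places tin at the unhindered terminus (E-vinylstannane) and leaves alkenes alone, and Stille coupling in the same flask retains the geometry of both partners.

Step 18
Reactants: 24 dienyl diol
Product: 25 target nonadecanoate
Conditions: nonadecanoyl chloride (1.1 equiv), pyridine, CH2Cl2, 0 °C
Reagents that add atoms: nonadecanoyl chloride, CCCCCCCCCCCCCCCCCCC(=O)Cl
Why: Acylation with an acid chloride and pyridine takes place at the primary hydroxyl, the tertiary allylic alcohol being too hindered to react at 0 °C.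

**Compound list**

1 | (S)-(+)-linalool, (3S)-3,7-dimethylocta-1,6-dien-3-ol | C=C[C@@](C)(O)CCC=C(C)C | starting material
2 | (3S)-3-[(tert-butyldimethylsilyl)oxy]-3,7-dimethylocta-1,6-diene | C=C[C@@](C)(O[Si](C)(C)C(C)(C)C)CCC=C(C)C | intermediate
3 | (4S)-4-[(tert-butyldimethylsilyl)oxy]-4-methylhex-5-enal | C=C[C@@](C)(O[Si](C)(C)C(C)(C)C)CCC=O | intermediate
4 | (4S)-4-[(tert-butyldimethylsilyl)oxy]-4-methylhex-5-en-1-ol | C=C[C@@](C)(O[Si](C)(C)C(C)(C)C)CCCO | intermediate
5 | (3S)-3-[(tert-butyldimethylsilyl)oxy]-6-iodo-3-methylhex-1-ene | C=C[C@@](C)(O[Si](C)(C)C(C)(C)C)CCCI | intermediate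
6 | [(4S)-4-[(tert-butyldimethylsilyl)oxy]-4-methylhex-5-en-1-yl]triphenylphosphonium iodide | C=C[C@@](C)(O[Si](C)(C)C(C)(C)C)CCC[P+](c1ccccc1)(c1ccccc1)c1ccccc1.[I-] | intermediate
7 | (R)-2,2-dimethyl-1,3-dioxolane-4-carbaldehyde (2,3-O-isopropylidene-D-glyceraldehyde) | O=C[C@H]1COC(C)(C)O1 | starting material
8 | ylide of 6, [(4S)-4-[(tert-butyldimethylsilyl)oxy]-4-methylhex-5-en-1-ylidene]triphenylphosphorane | C=C[C@@](C)(O[Si](C)(C)C(C)(C)C)CCC=P(c1ccccc1)(c1ccccc1)c1ccccc1 | intermediate
9 | (4S)-4-[(1Z,5S)-5-[(tert-butyldimethylsilyl)oxy]-5-methylhepta-1,6-dien-1-yl]-2,2-dimethyl-1,3-dioxolane | C=C[C@@](C)(O[Si](C)(C)C(C)(C)C)CC/C=C\[C@H]1COC(C)(C)O1 | intermediate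
10 | (2S,3Z,7S)-7-[(tert-butyldimethylsilyl)oxy]-7-methylnona-3,8-diene-1,2-diol | C=C[C@@](C)(O[Si](C)(C)C(C)(C)C)CC/C=C\[C@H](O)CO | intermediate
11 | methyl glycolate (methyl 2-hydroxyacetate) | COC(=O)CO | starting material
12 | methyl 2-[(tert-butyldiphenylsilyl)oxy]acetate | COC(=O)CO[Si](c1ccccc1)(c1ccccc1)C(C)(C)C | intermediate
13 | 1-[(tert-butyldiphenylsilyl)oxy]-4-(trimethylsilyl)but-3-yn-2-one | C[Si](C)(C)C#CC(=O)CO[Si](c1ccccc1)(c1ccccc1)C(C)(C)C | intermediate
14 | (4S)-2-{[(tert-butyldiphenylsilyl)oxy]methyl}-4-[(1Z,5S)-5-[(tert-butyldimethylsilyl)oxy]-5-methylhepta-1,6-dien-1-yl]-2-[(trimethylsilyl)ethynyl]-1,3-dioxolane, both epimers at C-2 | C=C[C@@](C)(O[Si](C)(C)C(C)(C)C)CC/C=C\[C@H]1COC(CO[Si](c2ccccc2)(c2ccccc2)C(C)(C)C)(C#C[Si](C)(C)C)O1 | intermediate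
15 | oxocarbenium ion from 14, opened at the allylic oxygen, alkoxide bound to SnCl4 | C=C[C@@](C)(O[Si](C)(C)C(C)(C)C)CC/C=C\[C@H](O[Sn-](Cl)(Cl)(Cl)Cl)C[O+]=C(CO[Si](c1ccccc1)(c1ccccc1)C(C)(C)C)C#C[Si](C)(C)C | intermediate
16 | (3R,4S,5S)-5-{[(tert-butyldiphenylsilyl)oxy]methyl}-4-[(3S)-3-[(tert-butyldimethylsilyl)oxy]-3-methylpent-4-en-1-yl]-5-[(trimethylsilyl)ethynyl]oxolane-3-carbaldehyde (formyl cis to the C-4 chain; chain cis to CH2OSi, trans to alkynyl) | O=C[C@H]1CO[C@@](C#C[Si](C)(C)C)(CO[Si](c2ccccc2)(c2ccccc2)C(C)(C)C)[C@H]1CC[C@](C)(O[Si](C)(C)C(C)(C)C)C=C | intermediate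
17 | (3S,4S,5S) epimer of 16 (formyl trans to the C-4 chain) | O=C[C@@H]1CO[C@@](C#C[Si](C)(C)C)(CO[Si](c2ccccc2)(c2ccccc2)C(C)(C)C)[C@H]1CC[C@](C)(O[Si](C)(C)C(C)(C)C)C=C | intermediate
18 | 1-[(3S,4S,5S)-5-{[(tert-butyldiphenylsilyl)oxy]methyl}-4-[(3S)-3-[(tert-butyldimethylsilyl)oxy]-3-methylpent-4-en-1-yl]-5-[(trimethylsilyl)ethynyl]oxolan-3-yl]but-3-en-1-ol, both carbinol epimers | C=CCC(O)[C@@H]1CO[C@@](C#C[Si](C)(C)C)(CO[Si](c2ccccc2)(c2ccccc2)C(C)(C)C)[C@H]1CC[C@](C)(O[Si](C)(C)C(C)(C)C)C=C | intermediate
19 | 1-[(3S,4S,5S)-5-{[(tert-butyldiphenylsilyl)oxy]methyl}-4-[(3S)-3-[(tert-butyldimethylsilyl)oxy]-3-methylpent-4-en-1-yl]-5-[(trimethylsilyl)ethynyl]oxolan-3-yl]but-3-en-1-one | C=CCC(=O)[C@@H]1CO[C@@](C#C[Si](C)(C)C)(CO[Si](c2ccccc2)(c2ccccc2)C(C)(C)C)[C@H]1CC[C@](C)(O[Si](C)(C)C(C)(C)C)C=C | intermediate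
20 | (2S,3S,4R)-2-{[(tert-butyldiphenylsilyl)oxy]methyl}-3-[(3S)-3-[(tert-butyldimethylsilyl)oxy]-3-methylpent-4-en-1-yl]-4-(hexa-1,5-dien-2-yl)-2-[(trimethylsilyl)ethynyl]oxolane | C=CCC(=C)[C@@H]1CO[C@@](C#C[Si](C)(C)C)(CO[Si](c2ccccc2)(c2ccccc2)C(C)(C)C)[C@H]1CC[C@](C)(O[Si](C)(C)C(C)(C)C)C=C | intermediate
21 | (1S,3aR,6Z,8S,10aS)-1-{[(tert-butyldiphenylsilyl)oxy]methyl}-8-[(tert-butyldimethylsilyl)oxy]-8-methyl-4-methylidene-1-[(trimethylsilyl)ethynyl]-3,3a,4,5,8,9,10,10a-octahydro-1H-cyclonona[c]furan (trans ring fusion) | C=C1C/C=C\[C@@](C)(O[Si](C)(C)C(C)(C)C)CC[C@H]2[C@H]1CO[C@@]2(C#C[Si](C)(C)C)CO[Si](c3ccccc3)(c3ccccc3)C(C)(C)C | intermediate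
22 | (1S,3aR,6Z,8S,10aS)-1-ethynyl-1-(hydroxymethyl)-8-methyl-4-methylidene-3,3a,4,5,8,9,10,10a-octahydro-1H-cyclonona[c]furan-8-ol | C=C1C/C=C\[C@@](C)(O)CC[C@H]2[C@H]1CO[C@@]2(C#C)CO | intermediate
23 | (E)-2-(tributylstannyl)ethenyl analogue of 22 | C=C1C/C=C\[C@@](C)(O)CC[C@H]2[C@H]1CO[C@@]2(/C=C/[Sn](CCCC)(CCCC)CCCC)CO | intermediate
24 | (1R,3aR,6Z,8S,10aS)-1-(hydroxymethyl)-8-methyl-4-methylidene-1-[(1E)-4-methylpenta-1,3-dien-1-yl]-3,3a,4,5,8,9,10,10a-octahydro-1H-cyclonona[c]furan-8-ol | C=C1C/C=C\[C@@](C)(O)CC[C@H]2[C@H]1CO[C@@]2(/C=C/C=C(C)C)CO | intermediate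
25 | CNP0120482.1, nonadecanoate of the primary alcohol of 24 | C=C1C/C=C\[C@@](C)(O)CC[C@H]2[C@H]1CO[C@@]2(/C=C/C=C(C)C)COC(=O)CCCCCCCCCCCCCCCCCC | target

**Count**

Total steps: 18. Longest linear sequence: 16 steps (steps 1–6 and 9–18, from 1); the ketone branch (steps 7–8) joins at step 9.

**Steps most likely to fail**

Step 10 (key step). What may go wrong: the two chair arrangements at the oxocarbenium carbon are not told apart cleanly (loss of control at the quaternary carbon), hydride shift competes with ring contraction, or the tertiary allylic silyl ether ionises under SnCl4. Fallback: the quaternary carbon is set by a boat-constrained ester enolate Claisen rearrangement of a dioxanone and the ring is contracted afterwards; it sets out from 10 and comes back at 16.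
- The primary hydroxyl of 10 is alkylated through its stannylene acetal (Bu2SnO; then CsF, DMF) with methyl 2-bromo-3-[(tert-butyldiphenylsilyl)oxy]propanoate F1 (from methyl 2-bromo-3-hydroxypropanoate, TBDPSCl, imidazole) to give the hydroxy ester F2.
- F2 lactonises (TsOH cat., toluene, 60 °C) to the 6-alkenyl-1,4-dioxan-2-one F3 (epimers at the enolisable carbon).
- Enolate Claisen rearrangement (LiN(SiMe3)2, Me3SiCl, Et3N, THF, −78 °C to rt) should give after work-up the dihydropyran acid F4. The lactone ring forces a boat, so with the Z-alkene the chain ends cis to CH2OSi and trans to the carboxyl group, and the S carbinol carbon fixes the absolute sense.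
- Me3SiCHN2 gives the methyl ester F5; one-flask reduction and homologation (i-Bu2AlH, −78 °C; then dimethyl (1-diazo-2-oxopropyl)phosphonate, K2CO3, MeOH) gives the alkyne F6; LiN(SiMe3)2 then Me3SiCl gives the silylalkyne F7.
- mCPBA epoxidises the ring olefin, the only 1,2-disubstituted alkene, to the epoxide F8. BF3·OEt2 at −78 °C opens it at the carbon remote from the ring oxygen with 1,2-shift of the OCH2 carbon (ring contraction of an epoxide to the aldehyde of the smaller ring), which gives 16 together with its C-3 epimer 17; step 11 converges both.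

Step 15. What may go wrong: oligomerisation by cross-metathesis outruns closure of the strained nine-membered ring, or the catalyst is drawn into the 1,1-disubstituted olefin. Fallback: the ring is closed before the carbonyl chemistry, on a substrate without the methylidene group; it sets out from 18 and comes back at 21. Ring-closing metathesis of the homoallylic alcohols 18 (second-generation Hoveyda–Grubbs catalyst, toluene, 1 mM, 80 °C), where only two terminal olefins are present and a free hydroxyl sits next to the allyl group, gives the cyclononenol F9. Dess–Martin oxidation gives the ring ketone F10, and methylenation with Zn/CH2Br2/TiCl4 gives 21.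

Step 17. What may go wrong: hydrostannation with the wrong regiochemistry at the hindered alkyne, or protodestannylation and acid-induced ionisation of the dienyl ether during the coupling. Fallback: the polarity of the coupling is reversed; it sets out from 22 and comes back at 24. Hydrozirconation (Cp2Zr(H)Cl in excess, THF; syn addition with zirconium at the terminus) and iodinolysis (I2, 0 °C) give the E-vinyl iodide F11. Suzuki–Miyaura coupling with 2-methylprop-1-enylboronic acid pinacol ester (Pd(PPh3)4, aqueous K3PO4, THF, 50 °C) under basic conditions gives 24.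

Further compounds
F1 | step 10 | methyl 2-bromo-3-[(tert-butyldiphenylsilyl)oxy]propanoate (racemic) | COC(=O)C(Br)CO[Si](c1ccccc1)(c1ccccc1)C(C)(C)C
F2 | step 10 | methyl 2-{[(2S,3Z,7S)-7-[(tert-butyldimethylsilyl)oxy]-2-hydroxy-7-methylnona-3,8-dien-1-yl]oxy}-3-[(tert-butyldiphenylsilyl)oxy]propanoate (epimers at the ester alpha carbon) | C=C[C@@](C)(O[Si](C)(C)C(C)(C)C)CC/C=C\[C@H](O)COC(CO[Si](c1ccccc1)(c1ccccc1)C(C)(C)C)C(=O)OC
F3 | step 10 | (6S)-6-[(1Z,5S)-5-[(tert-butyldimethylsilyl)oxy]-5-methylhepta-1,6-dien-1-yl]-3-{[(tert-butyldiphenylsilyl)oxy]methyl}-1,4-dioxan-2-one (epimers at C-3) | C=C[C@@](C)(O[Si](C)(C)C(C)(C)C)CC/C=C\[C@H]1COC(CO[Si](c2ccccc2)(c2ccccc2)C(C)(C)C)C(=O)O1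
F4 | step 10 | 2-{[(tert-butyldiphenylsilyl)oxy]methyl}-3-[(3S)-3-[(tert-butyldimethylsilyl)oxy]-3-methylpent-4-en-1-yl]-3,6-dihydro-2H-pyran-2-carboxylic acid (chain cis to CH2OSi) | OC(=O)[C@@]1(CO[Si](c2ccccc2)(c2ccccc2)C(C)(C)C)OCC=C[C@@H]1CC[C@](C)(O[Si](C)(C)C(C)(C)C)C=C
F5 | step 10 | methyl ester of F4 | COC(=O)[C@@]1(CO[Si](c2ccccc2)(c2ccccc2)C(C)(C)C)OCC=C[C@@H]1CC[C@](C)(O[Si](C)(C)C(C)(C)C)C=C
F6 | step 10 | 2-ethynyl analogue of F5 (ethynyl in place of the ester group) | C#C[C@@]1(CO[Si](c2ccccc2)(c2ccccc2)C(C)(C)C)OCC=C[C@@H]1CC[C@](C)(O[Si](C)(C)C(C)(C)C)C=C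
F7 | step 10 | 2-[(trimethylsilyl)ethynyl] analogue of F6 | C[Si](C)(C)C#C[C@@]1(CO[Si](c2ccccc2)(c2ccccc2)C(C)(C)C)OCC=C[C@@H]1CC[C@](C)(O[Si](C)(C)C(C)(C)C)C=C
F8 | step 10 | 4,5-epoxide of F7 (3,7-dioxabicyclo[4.1.0]heptane; either epoxide face) | C[Si](C)(C)C#C[C@@]1(CO[Si](c2ccccc2)(c2ccccc2)C(C)(C)C)OCC2OC2[C@@H]1CC[C@](C)(O[Si](C)(C)C(C)(C)C)C=C
F9 | step 15 | ring-closed secondary alcohol (4-hydroxy in place of 4-methylidene in 21; both carbinol epimers) | OC1C/C=C\[C@@](C)(O[Si](C)(C)C(C)(C)C)CC[C@H]2[C@H]1CO[C@@]2(C#C[Si](C)(C)C)CO[Si](c3ccccc3)(c3ccccc3)C(C)(C)C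
F10 | step 15 | ring ketone (4-oxo in place of 4-methylidene in 21) | O=C1C/C=C\[C@@](C)(O[Si](C)(C)C(C)(C)C)CC[C@H]2[C@H]1CO[C@@]2(C#C[Si](C)(C)C)CO[Si](c3ccccc3)(c3ccccc3)C(C)(C)C
F11 | step 17 | (E)-2-iodoethenyl analogue of 22 | C=C1C/C=C\[C@@](C)(O)CC[C@H]2[C@H]1CO[C@@]2(/C=C/I)CO
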